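## Retrosynthetic overview

- The acetate, the silyl ethers and the enal oxidation level are adjusted last. The (R)-allylic carbinol comes from CBS reduction of a dienone made from ring enal 23 and geranylbarium chloride, and 23 from an allyl group on the ring (hydroboration, oxidation, Wittig).
- In the ring, the tertiary carbinol comes from MeCeCl2 addition to a cyclohexanone, its α-quaternary carbon from Pd-catalysed decarboxylative allylation of an allyl β-keto ester, and the ketone from a nitro group (Nef).
- The only ring, the cyclohexane, is closed in one operation: an amine-catalysed formal [4+2] of acyclic dienal 7 (four ring carbons plus the enal) with allyl 2-methyl-3-nitroacrylate 12 (two ring carbons).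
- Enabling feature: the exocyclic tetrasubstituted enal C=C(CH3)–CHO on the ring. It makes the neighbouring ring CH (the one carrying the hydroxypropyl chain) its γ′-carbon and the ring CH2–CH2 on its other side a former vinyl group, so these four ring carbons are the diene of a cross-conjugated trienamine. The vicinal C(CH3)(chain)/C(CH3)(OH) pair is the dienophile, with nitro as latent ketone and the allyl ester as latent allyl group.
- Stereochemistry: the ring CH is set by the amine catalyst, the quaternary carbon and the tertiary carbinol are relayed from it by substrate control, the enal geometry follows from A(1,3) strain, and the remote carbinol is reagent-controlled.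

Key step: step 7

Assumption: the cinchona primary amine (quinine- or quinidine-derived) is taken to be the pseudo-enantiomer that, by shielding one face of the trienamine, leads to the (R)-configured ring CH.

## Route

Step 1
Reactants: 1 tert-butyl(4-iodobutoxy)dimethylsilane; 2 (E)-3-ethoxy-2-methylprop-2-enal
Product: 4 (E)-7-(tert-butyldimethylsilyloxy)-1-ethoxy-2-methylhept-1-en-3-ol (racemic), via silyloxybutyllithium 3 (not isolated)
Conditions: 1, t-BuLi (2.1 equiv), Et2O, −78 °C; then 2, −78 to 0 °C; aq. NaHCO3
Reagents that add atoms: none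
Why: Iodine–lithium exchange and 1,2-addition of the alkyllithium to the aldehyde of the vinylogous ester should give the allylic alcohol; the new carbinol centre is racemic and is removed in step 2.

Step 2
Reactants: 4 (E)-7-(tert-butyldimethylsilyloxy)-1-ethoxy-2-methylhept-1-en-3-ol
Product: 5 (E)-7-(tert-butyldimethylsilyloxy)-1-ethoxy-2-methylhept-1-en-3-one
Conditions: MnO2 (15 equiv), CH2Cl2, 25 °C
Reagents that add atoms: none
Why: Neutral allylic oxidation should give the β-ethoxy enone and avoids the acid-induced 1,3-transposition to which the enol ether carbinol is prone.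

Step 3
Reactants: 5 (E)-7-(tert-butyldimethylsilyloxy)-1-ethoxy-2-methylhept-1-en-3-one
Product: 7 3-[4-(tert-butyldimethylsilyloxy)butyl]-2-methylpenta-2,4-dienal (2E/2Z mixture, drawn 2E), via tertiary dienol 6 (not isolated)
Conditions: CH2=CHMgBr (1.5 equiv), CeCl3 (1.5 equiv), THF, −78 °C; then 1 M HCl, THF, 0 °C, 15 min
Reagents that add atoms: vinylmagnesium bromide, C=C[Mg]Br
Why: 1,2-Addition to the β-alkoxy enone and acid-induced loss of ethanol with 1,3-carbonyl transposition (Stork–Danheiser-type) should give the dienal; the geometry of the tetrasubstituted alkene is irrelevant because both isomers give the same trienamine in step 7.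

Step 4
Reactants: 8 sodium pyruvate
Product: 9 prop-2-enyl 2-oxopropanoate (allyl pyruvate)
Conditions: allyl bromide (1.2 equiv), DMF, 40 °C
Reagents that add atoms: allyl bromide, C=CCBr
Why: SN2 O-alkylation of the carboxylate should give the allyl ester.

Step 5
Reactants: 9 prop-2-enyl 2-oxopropanoate
Product: 10 prop-2-enyl 2-hydroxy-2-methyl-3-nitropropanoate (racemic)
Conditions: CH3NO2 (5 equiv), Et3N (0.1 equiv), 0 to 25 °C
Reagents that add atoms: nitromethane, C[N+](=O)[O-]
Why: Henry addition of nitromethane to the activated keto group should be fast; the racemic carbinol is eliminated in step 6.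

Step 6
Reactants: 10 prop-2-enyl 2-hydroxy-2-methyl-3-nitropropanoate
Product: 12 prop-2-enyl (E)-2-methyl-3-nitroprop-2-enoate, via mesylate 11 (not isolated)
Conditions: MsCl (1.2 equiv), Et3N (2.5 equiv), CH2Cl2, −20 to 0 °C
Reagents that add atoms: none
Why: Mesylation and E1cB elimination through the nitronate should give the conjugated nitroacrylate, mainly as the E isomer (nitro trans to the ester); its geometry has no consequence because the ester-bearing centre is reset in step 9.

Step 7
Reactants: 7 3-[4-(tert-butyldimethylsilyloxy)butyl]-2-methylpenta-2,4-dienal; 12 prop-2-enyl (E)-2-methyl-3-nitroprop-2-enoate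
Product: 14 prop-2-enyl (2R,3Z)-2-[3-(tert-butyldimethylsilyloxy)propyl]-3-(1-hydroxypropan-2-ylidene)-1-methyl-6-nitrocyclohexane-1-carboxylate (mixture at the ester and nitro carbons), via enal cycloadduct 13 (not isolated)
Conditions: 7 (1.0 equiv), 12 (1.3 equiv), 9-amino-9-deoxy-epi-quinine or 9-amino-9-deoxy-epi-quinidine (20 mol %, the pseudo-enantiomer that delivers (2R)-13), 2-fluorobenzoic acid (40 mol %), toluene, 25 °C; then MeOH, CeCl3·7H2O, NaBH4, −20 °C
Reagents that add atoms: none
Why: Proposed new method: the primary amine condenses with the α-branched dienal and γ′-deprotonation gives a cross-conjugated trienamine, whose γ′-carbon adds to the ester-bearing carbon of 12 (β to nitro), after which the nitronate closes onto the vinyl terminus by 1,6-addition to the vinylogous iminium ion, a formal and probably stepwise [4+2] that forms both ring bonds. The closest known reaction types are amine-catalysed cross-trienamine Diels–Alder reactions and dienamine vinylogous Michael additions to nitroalkenes. The cyclohexane closes in a Michael–Michael sequence whose second event is a 6-endo attack on the vinyl group. The ring CH bearing the silyloxypropyl chain is the only centre that must be controlled, and it is set by the catalyst shielding one face of the trienamine; the ester-bearing and nitro-bearing carbons may form as mixtures because they are erased in steps 8 and 9. Regioselectivity is secured by the nitro group (the stronger acceptor, so the ester-bearing carbon is the electrophile) and by the trienamine nitrogen (so the γ′-carbon is the nucleophile); closure at the vinyl CH2 rather than at the iminium carbon is favoured because that carbon is α-methylated and shielded by the catalyst. Hydrolysis with γ-protonation of the s-trans dienamine should give the conjugated enal with CHO syn to the substituted ring CH (the isomer of lower A(1,3) strain), and the in-situ Luche reduction locks this Z geometry.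

Step 8
Reactants: 14 prop-2-enyl (2R,3Z)-2-[3-(tert-butyldimethylsilyloxy)propyl]-3-(1-hydroxypropan-2-ylidene)-1-methyl-6-nitrocyclohexane-1-carboxylate
Product: 16 prop-2-enyl (2R,3Z)-2-[3-(tert-butyldimethylsilyloxy)propyl]-3-(1-hydroxypropan-2-ylidene)-1-methyl-6-oxocyclohexane-1-carboxylate (epimers at the ester carbon), via potassium nitronate 15 (not isolated)
Conditions: t-BuOK (1.1 equiv), THF, 0 °C; then aq. TiCl3 (4.5 equiv), NH4OAc buffer (pH 5–6), THF/H2O, 0 to 25 °C
Reagents that add atoms: water, O
Why: Reductive Nef reaction: trivalent titanium reduces the nitronate to the imine, which hydrolyses to the ketone under buffered conditions that the allyl ester, silyl ether and alkenes should survive.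

Step 9
Reactants: 16 prop-2-enyl (2R,3Z)-2-[3-(tert-butyldimethylsilyloxy)propyl]-3-(1-hydroxypropan-2-ylidene)-1-methyl-6-oxocyclohexane-1-carboxylate
Product: 17 (2S,3R,4Z)-3-[3-(tert-butyldimethylsilyloxy)propyl]-4-(1-hydroxypropan-2-ylidene)-2-methyl-2-(prop-2-enyl)cyclohexan-1-one
Conditions: Pd(PPh3)4 (5 mol %), THF, 25 °C
Reagents that add atoms: none
Why: Tsuji–Trost-type decarboxylative allylation: zerovalent palladium ionises the allyl ester, loss of CO2 gives the tetrasubstituted enolate regiospecifically, and the allyl group should add anti to the neighbouring silyloxypropyl chain (held pseudoaxial by A(1,2) and A(1,3) strain), which sets the quaternary centre and converges both epimers.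

Step 10
Reactants: 17 (2S,3R,4Z)-3-[3-(tert-butyldimethylsilyloxy)propyl]-4-(1-hydroxypropan-2-ylidene)-2-methyl-2-(prop-2-enyl)cyclohexan-1-one
Product: 18 (1S,2S,3R,4Z)-3-[3-(tert-butyldimethylsilyloxy)propyl]-4-(1-hydroxypropan-2-ylidene)-1,2-dimethyl-2-(prop-2-enyl)cyclohexan-1-ol
Conditions: MeLi (4 equiv), CeCl3 (anhydrous, 4 equiv), THF, −78 °C; aq. NH4Cl
Reagents that add atoms: methyllithium, [Li]C
Why: Organocerium 1,2-addition to the hindered, enolisable ketone; the methyl group should enter equatorially because the axial silyloxypropyl chain on the β-carbon blocks the other face, which places the new hydroxyl cis to that chain and to the ring methyl.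

Step 11
Reactants: 18 (1S,2S,3R,4Z)-3-[3-(tert-butyldimethylsilyloxy)propyl]-4-(1-hydroxypropan-2-ylidene)-1,2-dimethyl-2-(prop-2-enyl)cyclohexan-1-ol
Product: 19 bis(triethylsilyl) ether of 18 (primary allylic O–SiEt3 and tertiary O–SiEt3)
Conditions: TESOTf (3 equiv), 2,6-lutidine (5 equiv), CH2Cl2, −78 to 0 °C
Reagents that add atoms: triethylsilyl trifluoromethanesulfonate, CC[Si](CC)(CC)OS(=O)(=O)C(F)(F)F
Why: The silyl triflate silylates both the primary allylic and the hindered tertiary hydroxyl in one operation, which prevents lactol and oxa-Michael side reactions during the chain extension and leaves only the later secondary carbinol free for acetylation.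

Step 12
Reactants: 19 bis(triethylsilyl) ether
Product: 21 primary alcohol (19 with the allyl group converted to CH2CH2CH2OH), via alkylborane 20 (not isolated)
Conditions: 9-BBN (2 equiv), THF, 0 to 25 °C; then 3 M NaOH, 30% H2O2, 0 °C
Reagents that add atoms: hydrogen peroxide, OO
Why: Anti-Markovnikov hydroboration–oxidation; 9-BBN should react only with the monosubstituted alkene and leave the tetrasubstituted ring alkene untouched.

Step 13
Reactants: 21 primary alcohol
Product: 22 aldehyde (ring–CH2CH2–CHO)
Conditions: Dess–Martin periodinane (1.3 equiv), NaHCO3, CH2Cl2, 0 to 25 °C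
Reagents that add atoms: none
Why: Buffered Dess–Martin oxidation of the primary alcohol should give the aldehyde without touching the silyl ethers.

Step 14
Reactants: 22 aldehyde
Product: 23 (E)-enal (ring–CH2CH2–CH=C(CH3)–CHO)
Conditions: Ph3P=C(CH3)CHO (1.5 equiv), toluene, 90 °C
Reagents that add atoms: 2-(triphenyl-λ5-phosphanylidene)propanal, CC(C=O)=P(c1ccccc1)(c1ccccc1)c1ccccc1
Why: Wittig reaction of a stabilised formyl ylide with an aliphatic aldehyde should give the (E)-2-methyl enal, which fixes the trisubstituted side-chain alkene.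

Step 15
Reactants: 23 (E)-enal; 24 geranyl chloride
Product: 26 allylic alcohol (ring–CH2CH2–CH=C(CH3)–CH(OH)–CH2–CH=C(CH3)CH2CH2CH=C(CH3)2, both carbinol epimers), via geranylbarium chloride 25 (not isolated)
Conditions: BaI2, Li, biphenyl, THF, 25 °C (activated barium); 24, −78 °C; then 23, −78 °C; aq. NH4Cl
Reagents that add atoms: none
Why: Allylbarium reagents add 1,2 to aldehydes at their α-carbon with retention of the E geometry, so the linear geranyl carbinol should result; the carbinol configuration is not controlled here because it is reset in steps 16 and 17.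

Step 16
Reactants: 26 allylic alcohol
Product: 27 dienone (ring–CH2CH2–CH=C(CH3)–C(=O)–CH2–geranyl residue)
Conditions: Dess–Martin periodinane (1.3 equiv), NaHCO3, CH2Cl2, 0 °C
Reagents that add atoms: none
Why: Buffered oxidation of the allylic alcohol should give the enone without moving the skipped alkene into conjugation.

Step 17
Reactants: 27 dienone
Product: 28 (R)-allylic alcohol
Conditions: (S)-2-methyl-CBS-oxazaborolidine (0.5 equiv), catecholborane (2 equiv), toluene, −78 °C
Reagents that add atoms: none
Why: CBS reduction with the α-methyl alkenyl group as the large substituent should give the (R)-carbinol under reagent control; catecholborane at −78 °C does not hydroborate the alkenes.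

Step 18
Reactants: 28 (R)-allylic alcohol
Product: 29 (R)-allylic acetate
Conditions: Ac2O (3 equiv), pyridine, DMAP (0.1 equiv), CH2Cl2, 0 to 25 °C
Reagents that add atoms: acetic anhydride, CC(=O)OC(C)=O
Why: The secondary carbinol is the only free hydroxyl, so acylation should be clean.

Step 19
Reactants: 29 (R)-allylic acetate
Product: 30 triol acetate (free hydroxypropyl OH, primary allylic OH and tertiary OH)
Conditions: HF·pyridine, pyridine, THF, 0 to 25 °C
Reagents that add atoms: none
Why: Buffered fluoride-mediated desilylation should remove the tert-butyldimethylsilyl and both triethylsilyl groups while the allylic acetate survives.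

Step 20
Reactants: 30 triol acetate
Product: 31 target
Conditions: MnO2 (20 equiv), CH2Cl2, 25 °C
Reagents that add atoms: none
Why: MnO2 should oxidise only the allylic primary alcohol to the enal, with retention of the Z geometry, and leave the saturated primary alcohol, the tertiary alcohol and the acetate untouched.

## Compound list

1 | tert-butyl(4-iodobutoxy)dimethylsilane | CC(C)(C)[Si](C)(C)OCCCCI | starting material
2 | (E)-3-ethoxy-2-methylprop-2-enal | CCO/C=C(\C)C=O | starting material
3 | [4-(tert-butyldimethylsilyloxy)butyl]lithium | [Li]CCCCO[Si](C)(C)C(C)(C)C | intermediate (not isolated)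
4 | (E)-7-(tert-butyldimethylsilyloxy)-1-ethoxy-2-methylhept-1-en-3-ol, racemic | CCO/C=C(\C)C(O)CCCCO[Si](C)(C)C(C)(C)C | intermediate
5 | (E)-7-(tert-butyldimethylsilyloxy)-1-ethoxy-2-methylhept-1-en-3-one | CCO/C=C(\C)C(=O)CCCCO[Si](C)(C)C(C)(C)C | intermediate
6 | (E)-3-[4-(tert-butyldimethylsilyloxy)butyl]-1-ethoxy-2-methylpenta-1,4-dien-3-ol | CCO/C=C(\C)C(O)(C=C)CCCCO[Si](C)(C)C(C)(C)C | intermediate (not isolated)
7 | 3-[4-(tert-butyldimethylsilyloxy)butyl]-2-methylpenta-2,4-dienal (2E/2Z mixture, drawn 2E) | O=C/C(C)=C(/C=C)CCCCO[Si](C)(C)C(C)(C)C | intermediate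
8 | sodium pyruvate | CC(=O)C(=O)[O-].[Na+] | starting material
9 | prop-2-enyl 2-oxopropanoate | CC(=O)C(=O)OCC=C | intermediate
10 | prop-2-enyl 2-hydroxy-2-methyl-3-nitropropanoate, racemic | CC(O)(C[N+](=O)[O-])C(=O)OCC=C | intermediate
11 | prop-2-enyl 2-methyl-2-(methylsulfonyloxy)-3-nitropropanoate | CC(OS(C)(=O)=O)(C[N+](=O)[O-])C(=O)OCC=C | intermediate (not isolated)
12 | prop-2-enyl (E)-2-methyl-3-nitroprop-2-enoate | C=CCOC(=O)/C(C)=C/[N+](=O)[O-] | intermediate
13 | prop-2-enyl (2R,3Z)-2-[3-(tert-butyldimethylsilyloxy)propyl]-1-methyl-6-nitro-3-(1-oxopropan-2-ylidene)cyclohexane-1-carboxylate (mixture at the ester and nitro carbons) | C=CCOC(=O)C1(C)[C@H](CCCO[Si](C)(C)C(C)(C)C)/C(=C(/C)C=O)CCC1[N+](=O)[O-] | intermediate (not isolated)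
14 | prop-2-enyl (2R,3Z)-2-[3-(tert-butyldimethylsilyloxy)propyl]-3-(1-hydroxypropan-2-ylidene)-1-methyl-6-nitrocyclohexane-1-carboxylate (mixture at the ester and nitro carbons) | C=CCOC(=O)C1(C)[C@H](CCCO[Si](C)(C)C(C)(C)C)/C(=C(/C)CO)CCC1[N+](=O)[O-] | intermediate
15 | potassium nitronate of 14 | C=CCOC(=O)C1(C)[C@H](CCCO[Si](C)(C)C(C)(C)C)/C(=C(/C)CO)CCC1=[N+]([O-])[O-].[K+] | intermediate (not isolated)
16 | prop-2-enyl (2R,3Z)-2-[3-(tert-butyldimethylsilyloxy)propyl]-3-(1-hydroxypropan-2-ylidene)-1-methyl-6-oxocyclohexane-1-carboxylate (epimers at the ester carbon) | C=CCOC(=O)C1(C)[C@H](CCCO[Si](C)(C)C(C)(C)C)/C(=C(/C)CO)CCC1=O | intermediate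
17 | (2S,3R,4Z)-3-[3-(tert-butyldimethylsilyloxy)propyl]-4-(1-hydroxypropan-2-ylidene)-2-methyl-2-(prop-2-enyl)cyclohexan-1-one | C=CC[C@@]1(C)[C@H](CCCO[Si](C)(C)C(C)(C)C)/C(=C(/C)CO)CCC1=O | intermediate
18 | (1S,2S,3R,4Z)-3-[3-(tert-butyldimethylsilyloxy)propyl]-4-(1-hydroxypropan-2-ylidene)-1,2-dimethyl-2-(prop-2-enyl)cyclohexan-1-ol | C=CC[C@@]1(C)[C@H](CCCO[Si](C)(C)C(C)(C)C)/C(=C(/C)CO)CC[C@]1(C)O | intermediate
19 | bis(triethylsilyl) ether of 18 | C=CC[C@@]1(C)[C@H](CCCO[Si](C)(C)C(C)(C)C)/C(=C(/C)CO[Si](CC)(CC)CC)CC[C@]1(C)O[Si](CC)(CC)CC | intermediate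
20 | B-alkyl-9-borabicyclo[3.3.1]nonane from 19 | C3CC4CCCC(C3)B4CCC[C@@]1(C)[C@H](CCCO[Si](C)(C)C(C)(C)C)/C(=C(/C)CO[Si](CC)(CC)CC)CC[C@]1(C)O[Si](CC)(CC)CC | intermediate (not isolated)
21 | primary alcohol (3-hydroxypropyl chain on the quaternary carbon) | OCCC[C@@]1(C)[C@H](CCCO[Si](C)(C)C(C)(C)C)/C(=C(/C)CO[Si](CC)(CC)CC)CC[C@]1(C)O[Si](CC)(CC)CC | intermediate
22 | aldehyde (3-oxopropyl chain on the quaternary carbon) | O=CCC[C@@]1(C)[C@H](CCCO[Si](C)(C)C(C)(C)C)/C(=C(/C)CO[Si](CC)(CC)CC)CC[C@]1(C)O[Si](CC)(CC)CC | intermediate
23 | (E)-2-methyl enal (ring–CH2CH2–CH=C(CH3)–CHO) | O=C/C(C)=C/CC[C@@]1(C)[C@H](CCCO[Si](C)(C)C(C)(C)C)/C(=C(/C)CO[Si](CC)(CC)CC)CC[C@]1(C)O[Si](CC)(CC)CC | intermediate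
24 | geranyl chloride | ClC/C=C(\C)CCC=C(C)C | starting material
25 | geranylbarium chloride | Cl[Ba]C/C=C(\C)CCC=C(C)C | intermediate (not isolated)
26 | allylic alcohol, both carbinol epimers | OC(C/C=C(\C)CCC=C(C)C)/C(C)=C/CC[C@@]1(C)[C@H](CCCO[Si](C)(C)C(C)(C)C)/C(=C(/C)CO[Si](CC)(CC)CC)CC[C@]1(C)O[Si](CC)(CC)CC | intermediate
27 | dienone | O=C(C/C=C(\C)CCC=C(C)C)/C(C)=C/CC[C@@]1(C)[C@H](CCCO[Si](C)(C)C(C)(C)C)/C(=C(/C)CO[Si](CC)(CC)CC)CC[C@]1(C)O[Si](CC)(CC)CC | intermediate
28 | (R)-allylic alcohol | O[C@H](C/C=C(\C)CCC=C(C)C)/C(C)=C/CC[C@@]1(C)[C@H](CCCO[Si](C)(C)C(C)(C)C)/C(=C(/C)CO[Si](CC)(CC)CC)CC[C@]1(C)O[Si](CC)(CC)CC | intermediate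
29 | (R)-allylic acetate, fully silylated | CC(=O)O[C@H](C/C=C(\C)CCC=C(C)C)/C(C)=C/CC[C@@]1(C)[C@H](CCCO[Si](C)(C)C(C)(C)C)/C(=C(/C)CO[Si](CC)(CC)CC)CC[C@]1(C)O[Si](CC)(CC)CC | intermediate
30 | triol acetate | CC(=O)O[C@H](C/C=C(\C)CCC=C(C)C)/C(C)=C/CC[C@@]1(C)[C@H](CCCO)/C(=C(/C)CO)CC[C@]1(C)O | intermediate
31 | CNP0421354.1 | CC(=O)O[C@H](C/C=C(\C)CCC=C(C)C)/C(C)=C/CC[C@@]1(C)[C@H](CCCO)/C(=C(/C)C=O)CC[C@]1(C)O | target

## Step count and risks

Total step count: 20. Longest linear sequence: 17 steps (steps 1–3 and 7–20).

Steps most likely to fail: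

Step 7. The amine-catalysed annulation may suffer from slow condensation of the α-branched dienal with the catalyst, reversible aza-Michael capture of the catalyst by the nitroacrylate, ring closure at the iminium carbon instead of the vinyl terminus, insufficient facial control, or γ-epimerisation of the product enal before reduction. The fallback uses known thermal siloxydiene/nitroalkene Diels–Alder chemistry and a resolution. It sets out from 7, which is converted with TBSOTf and Et3N (CH2Cl2, −78 °C) into the cross-conjugated silyl trienol ether F1. F1 is heated gently with 12 in toluene (0 to 40 °C) to give the racemic silyl dienol ether cycloadduct F2. Mild acid (oxalic acid, wet THF) hydrolyses F2 to the racemic enal F3, and Luche reduction gives the racemic allylic alcohol F4. Preparative chromatography on a chiral stationary phase delivers the (2R) enantiomer, which is 14, where the route is rejoined.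

Step 8. The Nef reaction may stall because the nitro carbon is neopentyl, or the nitronate may be hydrolysed too slowly so that the allyl ester or the silyl ether is lost. The fallback sets out from 14 and unmasks the ketone in two separate stages. Reduction of the nitro group with SnCl2·2H2O, PhSH and Et3N (MeCN, 25 °C) gives the oxime F5. Transoximation with glyoxylic acid and NaOAc in aqueous THF then gives ketone 16, where the route is rejoined.

Step 10. The addition may show poor facial selectivity, because the axial allyl group on the α-carbon hinders the equatorial trajectory, or enolisation may return the ketone. The fallback sets out from 17 and replaces kinetic addition by a thermodynamically controlled Corey–Chaykovsky reaction. Dimethylsulfoxonium methylide (Me3S(O)I, NaH, DMSO) gives the spiro-epoxide F6 with the new C–C bond equatorial. Reductive opening at the CH2 terminus with LiEt3BH (THF, 0 to 25 °C) gives tertiary alcohol 18, where the route is rejoined.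

Further compounds
F1 | step 7 | tert-butyldimethylsilyl trienol ether of 7 (mixture of geometric isomers) | CC(C)(C)[Si](C)(C)OC=C(C)C(=CCCCO[Si](C)(C)C(C)(C)C)C=C
F2 | step 7 | racemic silyl dienol ether cycloadduct | C=CCOC(=O)C1(C)C(CCCO[Si](C)(C)C(C)(C)C)C(C(C)=CO[Si](C)(C)C(C)(C)C)=CCC1[N+](=O)[O-]
F3 | step 7 | racemic enal cycloadduct (racemate of 13) | C=CCOC(=O)C1(C)C(CCCO[Si](C)(C)C(C)(C)C)/C(=C(/C)C=O)CCC1[N+](=O)[O-]
F4 | step 7 | racemic allylic alcohol (racemate of 14) | C=CCOC(=O)C1(C)C(CCCO[Si](C)(C)C(C)(C)C)/C(=C(/C)CO)CCC1[N+](=O)[O-]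
F5 | step 8 | oxime of 16 | C=CCOC(=O)C1(C)[C@H](CCCO[Si](C)(C)C(C)(C)C)/C(=C(/C)CO)CCC1=NO
F6 | step 10 | spiro-epoxide from 17 | C=CC[C@@]1(C)[C@H](CCCO[Si](C)(C)C(C)(C)C)/C(=C(/C)CO)CC[C@]1(C2)O2
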